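A direct plan would first make the diaryl ether bonds of the B–C–D core by two sterically graded SNAr reactions of a bromohydroquinone with two fluorobenzaldehydes (trialdehyde A1), then oxidise the three formyl groups to phenols (dibromo triphenol A2).
One flask would then close the dioxin by copper-catalysed Ullmann coupling and the furan by palladium-catalysed C–H arylation (pentacyclic bis-phenol A3); a twofold Ullmann O-arylation would add rings A and E (nonamethyl ether A4), and Lewis-acid demethylation would free nine phenols.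
Weakest: the C–H arylation that closes the furan in A2 → A3 has to pick one of two ring C C–H bonds on a substrate with three free phenols at high dilution; nothing in close precedent fixes that choice, and the wrong choice gives an isomeric core.
Weak: the twofold O-arylation of A3 couples two phenols that each sit between two ortho oxygens with an electron-rich aryl iodide, so the slowest ether bonds are made last, on the most valuable intermediate.
Weak: the double SNAr to A1 separates two phenoxides of an oxidation-prone hydroquinone by steric demand only, and the three formyl groups serve only as activators that are then oxidised off.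

Retrosynthetic overview
Labels: ring B = B1 (O–ring A), B2 (OH), B3 (H), B4 (OH), B5 and B6 (dioxin carbons); ring C = C1 (dioxin, bonded through O to B6), C2 (OH), C3 (H), C4 (furan O), C5 (biaryl carbon), C6 (dioxin, bonded through O to B5); ring D = D1 (furan O), D2 (O–ring E), D3 (OH), D4 (H), D5 (OH), D6 (biaryl carbon).
Feature used: the oxygens on C1/C4 of ring C and on B2/B5 of ring B are para, so both rings are latent 1,4-benzoquinones; the two outer halves (ring A–O–ring B and ring E–O–ring D) are one and the same 2-aryloxy-5-methoxyresorcinol, joined to ring C through its C1–O position and its C6.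
Key disconnection: the biaryl bond C5–D6 and the furan C–O bond at D1 are formed together by acid-mediated [3+2] condensation of 2-bromo-6-methoxy-1,4-benzoquinone (ring C, polarity reversed) with that resorcinol, a union of two phenol carbons of like polarity.
The dioxin follows: the same resorcinol is oxidised to a chloroquinone (ring B with ring A), the ring C phenol adds to it by addition–elimination (C1–O–B6), and after reduction an intramolecular Ullmann coupling closes C6–O–B5; the ring order is furan, then dioxin.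
Design gains: the site of C–C bond formation is fixed by quinone polarity and by the symmetry of the nucleophile, not by a choice between C–H bonds; rings A and E enter in step 1 on a simple phenol, so there is no late O-arylation of hindered phenols and no formyl on/off sequence.

Key step: step 4

Remark: the target is achiral, so no stereocentre has to be set; 2,6-dibromo-4-methoxyphenol, (3,5-dimethoxyphenyl)boronic acid and 5-bromovanillin are taken as commercial.

Step 1
Reactants: 1 2,6-dibromo-4-methoxyphenol; 2 (3,5-dimethoxyphenyl)boronic acid (2 equiv)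
Product: 3 1,3-dibromo-2-(3,5-dimethoxyphenoxy)-5-methoxybenzene
Conditions: Cu(OAc)2 (20 mol %), pyridine (3 equiv), 4 Å MS, CH2Cl2, O2 (1 atm), rt
Reagents that add atoms: none
Why: Chan–Lam–Evans oxidative O-arylation, which was devised for 2,6-dihalophenols of the thyroxine type and leaves the two aryl bromides untouched at room temperature.

Step 2
Reactants: 3 1,3-dibromo-2-(3,5-dimethoxyphenoxy)-5-methoxybenzene
Product: 4 2-(3,5-dimethoxyphenoxy)-5-methoxybenzene-1,3-diol
Conditions: Pd2(dba)3 (2 mol %), tBuXPhos (8 mol %), KOH (6 equiv), 1,4-dioxane/H2O, 100 °C, Ar; then aq. HCl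
Reagents that add atoms: potassium hydroxide, [K+].[OH-]
Why: Palladium-catalysed hydroxylation of aryl bromides with hydroxide (biaryl phosphine C–O coupling) should convert the two equivalent bromides, each with only one ortho substituent, into the symmetric resorcinol.

Step 3
Reactants: 5 5-bromovanillin (3-bromo-4-hydroxy-5-methoxybenzaldehyde)
Product: 7 2-bromo-6-methoxy-1,4-benzoquinone, via hydroquinone 6 (not isolated)
Conditions: 30% H2O2 (1.2 equiv), aq. NaOH (1.1 equiv), 0 °C → rt, N2; HCl; then NaIO4 (1.1 equiv), CH2Cl2/H2O, rt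
Reagents that add atoms: hydrogen peroxide, OO
Why: Dakin oxidation of the para-hydroxybenzaldehyde (aryl migration in the peroxide adduct, formate hydrolysed in base) gives the hydroquinone, which periodate oxidises to the para-quinone.

Step 4
Reactants: 4 2-(3,5-dimethoxyphenoxy)-5-methoxybenzene-1,3-diol (1.5 equiv); 7 2-bromo-6-methoxy-1,4-benzoquinone
Product: 9 1-bromo-6-(3,5-dimethoxyphenoxy)-3,9-dimethoxydibenzo[b,d]furan-2,7-diol, via biaryl hydroquinone 8 (not isolated)
Conditions: 7 added over 3 h to 4 and TsOH·H2O (0.3 equiv), AcOH, 50 °C, Ar; then 70 °C, 2 h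
Reagents that add atoms: none
Why: The acid-activated quinone 7 is attacked by the resorcinol carbon C4/C6 of 4 (vinylogous Friedel–Crafts or Michael addition) at the quinone carbon para to OMe and next to C–Br, and tautomerisation gives biaryl hydroquinone 8; the hydroquinone oxygen next to the new bond then adds to C1 of the keto tautomer of ring D (5-exo-trig) and loss of water gives the furan. The closest known reaction type is the acid-catalysed condensation of 1,4-benzoquinones with resorcinols, phloroglucinols or cyclic 1,3-diones to 2-hydroxydibenzofurans (the benzofuran variant of the Nenitzescu reaction). Site selectivity on the quinone comes from the methoxy group, which makes its own β-carbon an enol ether carbon and leaves the carbon beside bromine as the Michael terminus; on 4 the two reactive carbons are equivalent by symmetry, C2 is blocked by the aryloxy group, and ring E, a triether without free OH, should be far less nucleophilic in acetic acid. Only the hydroquinone OH ortho to the biaryl bond can reach ring D, and it should displace the free OH (through the keto tautomer) and not the OMe on the other flank, which places the furan oxygen next to the ring E ether. Slow addition of 7 to excess 4 under argon with the acid present from the start should keep 8 from being oxidised by 7 to an aryl quinone, whose ring D hydroxyl would displace bromide and close the furan at the wrong carbon. No stereocentre is formed.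

Step 5
Reactants: 9 1-bromo-6-(3,5-dimethoxyphenoxy)-3,9-dimethoxydibenzo[b,d]furan-2,7-diol
Product: 10 1-bromo-7-[(tert-butyldimethylsilyl)oxy]-6-(3,5-dimethoxyphenoxy)-3,9-dimethoxydibenzo[b,d]furan-2-ol
Conditions: TBSCl (1.05 equiv), imidazole (2.2 equiv), DMF, 0 °C
Reagents that add atoms: tert-butyldimethylsilyl chloride, C[Si](C)(Cl)C(C)(C)C
Why: Imidazole-mediated silylation is governed by steric access, so the ring D hydroxyl (one ortho substituent) should react while the ring C hydroxyl between Br and OMe stays free.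

Step 6
Reactants: 4 2-(3,5-dimethoxyphenoxy)-5-methoxybenzene-1,3-diol
Product: 12 3-chloro-2-(3,5-dimethoxyphenoxy)-5-methoxy-1,4-benzoquinone, via hydroxyquinone 11 (not isolated)
Conditions: (KSO3)2NO (Fremy's salt, 2.5 equiv), KH2PO4 buffer, acetone/H2O, 0 °C → rt; extraction; then SOCl2 (3 equiv), pyridine (cat.), CH2Cl2, 0 → 40 °C
Reagents that add atoms: potassium nitrosodisulfonate (Fremy's salt), [K+].[K+].[O]N(S(=O)(=O)[O-])S(=O)(=O)[O-]; thionyl chloride, O=S(Cl)Cl
Why: Teuber oxidation attacks the free position para to one resorcinol OH (either OH gives the same 2-hydroxy-1,4-benzoquinone by symmetry, and ring A has no free OH), and thionyl chloride then turns this vinylogous acid into the vinylogous acid chloride of the more stable para-quinone tautomer.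

Step 7
Reactants: 10 1-bromo-7-[(tert-butyldimethylsilyl)oxy]-6-(3,5-dimethoxyphenoxy)-3,9-dimethoxydibenzo[b,d]furan-2-ol; 12 3-chloro-2-(3,5-dimethoxyphenoxy)-5-methoxy-1,4-benzoquinone (1.1 equiv)
Product: 13 3-{[1-bromo-7-(tert-butyldimethylsilyloxy)-6-(3,5-dimethoxyphenoxy)-3,9-dimethoxydibenzo[b,d]furan-2-yl]oxy}-2-(3,5-dimethoxyphenoxy)-5-methoxy-1,4-benzoquinone
Conditions: K2CO3 (1.5 equiv), MeCN, −20 → 0 °C, Ar
Reagents that add atoms: none
Why: Addition–elimination on a haloquinone (vinylogous acyl substitution): the phenoxide of 10 has all its ortho and para carbons substituted and can react only at oxygen, and loss of chloride is irreversible whereas addition at the aryloxy- or methoxy-bearing carbons is reversible.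

Step 8
Reactants: 13 the aryloxyquinone
Product: 16 phlorofucofuroeckol A heptamethyl ether (OMe on both oxygens of ring A and of ring E and on B4 C2 D5; free OH at B2 and D3), via hydroquinone 14 (not isolated), via silyl ether 15 (not isolated)
Conditions: Na2S2O4 (4 equiv), THF/H2O, rt, Ar; organic phase dried and concentrated under Ar; then CuI (20 mol %), 2,2,6,6-tetramethylheptane-3,5-dione (40 mol %), Cs2CO3 (4 equiv), degassed NMP (0.01 M), 110 °C; then TBAF (2 equiv), THF, rt; aq. NH4Cl
Reagents that add atoms: none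
Why: Dithionite reduces the quinone to hydroquinone 14, an intramolecular Ullmann diaryl ether synthesis then closes the six-membered dioxin between the B5 hydroxyl (the only one within reach) and the C6 bromide with neither ring activated for a Smiles shift, and fluoride removes the silyl ether.

Step 9
Reactants: 16 the heptamethyl ether
Product: 17 phlorofucofuroeckol A
Conditions: BBr3 (20 equiv), CH2Cl2, −78 °C → rt; ice-water; Sephadex LH-20 (MeOH)
Reagents that add atoms: none
Why: Lewis-acid ether cleavage, in which bromide attacks only the methyl carbons of the seven aryl methyl ethers, so the diaryl ether, dioxin and furan C(sp2)–O bonds should stay intact.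

Compound list
1 | 2,6-dibromo-4-methoxyphenol | COc1cc(Br)c(O)c(Br)c1 | starting material
2 | (3,5-dimethoxyphenyl)boronic acid | COc1cc(OC)cc(B(O)O)c1 | starting material
3 | 1,3-dibromo-2-(3,5-dimethoxyphenoxy)-5-methoxybenzene | COc1cc(Br)c(Oc2cc(OC)cc(OC)c2)c(Br)c1 | intermediate
4 | 2-(3,5-dimethoxyphenoxy)-5-methoxybenzene-1,3-diol | COc1cc(O)c(Oc2cc(OC)cc(OC)c2)c(O)c1 | intermediate
5 | 5-bromovanillin | O=Cc1cc(Br)c(O)c(OC)c1 | starting material
6 | 2-bromo-6-methoxybenzene-1,4-diol | Oc1cc(Br)c(O)c(OC)c1 | intermediate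
7 | 2-bromo-6-methoxy-1,4-benzoquinone | O=C1C=C(Br)C(=O)C(OC)=C1 | intermediate
8 | 2-bromo-3-[3-(3,5-dimethoxyphenoxy)-2,4-dihydroxy-6-methoxyphenyl]-6-methoxybenzene-1,4-diol | Oc1c(OC)cc(O)c(c1Br)-c1c(O)c(Oc2cc(OC)cc(OC)c2)c(O)cc1OC | intermediate
9 | 1-bromo-6-(3,5-dimethoxyphenoxy)-3,9-dimethoxydibenzo[b,d]furan-2,7-diol | Oc1c(OC)cc2oc3c(Oc4cc(OC)cc(OC)c4)c(O)cc(OC)c3c2c1Br | intermediate
10 | 1-bromo-7-[(tert-butyldimethylsilyl)oxy]-6-(3,5-dimethoxyphenoxy)-3,9-dimethoxydibenzo[b,d]furan-2-ol | Oc1c(OC)cc2oc3c(Oc4cc(OC)cc(OC)c4)c(O[Si](C)(C)C(C)(C)C)cc(OC)c3c2c1Br | intermediate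
11 | 2-(3,5-dimethoxyphenoxy)-3-hydroxy-5-methoxy-1,4-benzoquinone | O=C1C=C(OC)C(=O)C(O)=C1Oc1cc(OC)cc(OC)c1 | intermediate
12 | 3-chloro-2-(3,5-dimethoxyphenoxy)-5-methoxy-1,4-benzoquinone | O=C1C=C(OC)C(=O)C(Cl)=C1Oc1cc(OC)cc(OC)c1 | intermediate
13 | 3-{[1-bromo-7-(tert-butyldimethylsilyloxy)-6-(3,5-dimethoxyphenoxy)-3,9-dimethoxydibenzo[b,d]furan-2-yl]oxy}-2-(3,5-dimethoxyphenoxy)-5-methoxy-1,4-benzoquinone | O=C1C=C(OC)C(=O)C(Oc2c(OC)cc3oc4c(Oc5cc(OC)cc(OC)c5)c(O[Si](C)(C)C(C)(C)C)cc(OC)c4c3c2Br)=C1Oc1cc(OC)cc(OC)c1 | intermediate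
14 | hydroquinone of 13 (the same substituents on benzene-1,4-diol) | Oc1cc(OC)c(O)c(Oc2c(OC)cc3oc4c(Oc5cc(OC)cc(OC)c5)c(O[Si](C)(C)C(C)(C)C)cc(OC)c4c3c2Br)c1Oc1cc(OC)cc(OC)c1 | intermediate
15 | 16 with the D3 hydroxyl as tert-butyldimethylsilyl ether | COc1cc(OC)cc(Oc2c(O)cc(OC)c3c2Oc2c(OC)cc4oc5c(Oc6cc(OC)cc(OC)c6)c(O[Si](C)(C)C(C)(C)C)cc(OC)c5c4c2O3)c1 | intermediate
16 | phlorofucofuroeckol A heptamethyl ether (free OH at B2 and D3) | COc1cc(OC)cc(Oc2c(O)cc(OC)c3c2Oc2c(OC)cc4oc5c(Oc6cc(OC)cc(OC)c6)c(O)cc(OC)c5c4c2O3)c1 | intermediate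
17 | phlorofucofuroeckol A (achiral) | Oc1cc(O)cc(Oc2c(O)cc(O)c3c2Oc2c(O)cc4oc5c(Oc6cc(O)cc(O)c6)c(O)cc(O)c5c4c2O3)c1 | target

Total steps: 9. Longest linear sequence: 7 (steps 1, 2, 4, 5, 7, 8, 9).

Steps most likely to fail

Step 4. What may go wrong: redox exchange between hydroquinone 8 and unreacted quinone 7, followed by displacement of bromide by the ring D hydroxyl (furan closed at C6), or a second arylation of 4. The fallback would form the biaryl bond at the phenol oxidation level, with no quinone in the flask. It sets out from 5: bromination (Br2, Fe powder, AcOH) would give 2,3-dibromo-4-hydroxy-5-methoxybenzaldehyde F1. A copper-mediated Hurtley-type C-arylation of resorcinol 4 with the bromide ortho to the formyl group of F1 (CuI, K3PO4, DMSO, 80 °C) would give 3-bromo-2-[3-(3,5-dimethoxyphenoxy)-2,4-dihydroxy-6-methoxyphenyl]-4-hydroxy-5-methoxybenzaldehyde F2. Dakin oxidation of F2 (H2O2, aq. NaOH) would come back to the route at hydroquinone 8, which TsOH in AcOH would cyclise to 9.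

Step 7. What may go wrong: electron transfer from the hindered phenoxide to the chloroquinone, or exchange of the ring A aryloxy group of 12 in place of chloride substitution, which would scramble the positions of ring A and the C/D unit on ring B. The fallback would make the ether at the arene level and the quinone afterwards. It sets out from 3: bromine–lithium exchange with one equivalent of n-BuLi and B(OiPr)3 would give [3-bromo-2-(3,5-dimethoxyphenoxy)-5-methoxyphenyl]boronic acid F3. Chan–Lam–Evans coupling of F3 with phenol 10 (Cu(OAc)2, pyridine, O2, as in step 1) would give 1-bromo-2-[3-bromo-2-(3,5-dimethoxyphenoxy)-5-methoxyphenoxy]-7-[(tert-butyldimethylsilyl)oxy]-6-(3,5-dimethoxyphenoxy)-3,9-dimethoxydibenzo[b,d]furan F4. Palladium-catalysed hydroxylation of the less hindered ring B bromide (benzaldoxime as hydroxide surrogate, Cs2CO3, DMF) would give 3-{[1-bromo-7-(tert-butyldimethylsilyloxy)-6-(3,5-dimethoxyphenoxy)-3,9-dimethoxydibenzo[b,d]furan-2-yl]oxy}-2-(3,5-dimethoxyphenoxy)-5-methoxyphenol F5. Teuber oxidation of F5 with (KSO3)2NO at its free para position would come back to the route at 13.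

Step 6. What may go wrong: over-oxidation of the electron-rich resorcinol, attack of the chlorinating agent on ring A, or chlorination of the ortho-quinone tautomer of 11. The fallback would take halogen and quinone from the vanillin series and add ring A by substitution. It sets out from 5: bromination to 2,3-dibromo-4-hydroxy-5-methoxybenzaldehyde F1, Dakin oxidation to 2,3-dibromo-5-methoxybenzene-1,4-diol F6, and NaIO4 oxidation to 2,3-dibromo-5-methoxy-1,4-benzoquinone F7. Addition–elimination of 3,5-dimethoxyphenol (K2CO3, MeCN, −20 °C) at the bromide para to OMe would give 3-bromo-2-(3,5-dimethoxyphenoxy)-5-methoxy-1,4-benzoquinone F8. F8 would take the place of 12 in step 7, and the route is rejoined at 13.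

Further compounds
F1 | step 4 | 2,3-dibromo-4-hydroxy-5-methoxybenzaldehyde | O=Cc1cc(OC)c(O)c(Br)c1Br
F2 | step 4 | 3-bromo-2-[3-(3,5-dimethoxyphenoxy)-2,4-dihydroxy-6-methoxyphenyl]-4-hydroxy-5-methoxybenzaldehyde | O=Cc1cc(OC)c(O)c(Br)c1-c1c(O)c(Oc2cc(OC)cc(OC)c2)c(O)cc1OC
F3 | step 7 | [3-bromo-2-(3,5-dimethoxyphenoxy)-5-methoxyphenyl]boronic acid | COc1cc(Br)c(Oc2cc(OC)cc(OC)c2)c(B(O)O)c1
F4 | step 7 | 1-bromo-2-[3-bromo-2-(3,5-dimethoxyphenoxy)-5-methoxyphenoxy]-7-[(tert-butyldimethylsilyl)oxy]-6-(3,5-dimethoxyphenoxy)-3,9-dimethoxydibenzo[b,d]furan | COc1cc(Br)c(Oc2cc(OC)cc(OC)c2)c(Oc2c(OC)cc3oc4c(Oc5cc(OC)cc(OC)c5)c(O[Si](C)(C)C(C)(C)C)cc(OC)c4c3c2Br)c1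
F5 | step 7 | 3-{[1-bromo-7-(tert-butyldimethylsilyloxy)-6-(3,5-dimethoxyphenoxy)-3,9-dimethoxydibenzo[b,d]furan-2-yl]oxy}-2-(3,5-dimethoxyphenoxy)-5-methoxyphenol | COc1cc(O)c(Oc2cc(OC)cc(OC)c2)c(Oc2c(OC)cc3oc4c(Oc5cc(OC)cc(OC)c5)c(O[Si](C)(C)C(C)(C)C)cc(OC)c4c3c2Br)c1
F6 | step 6 | 2,3-dibromo-5-methoxybenzene-1,4-diol | Oc1cc(OC)c(O)c(Br)c1Br
F7 | step 6 | 2,3-dibromo-5-methoxy-1,4-benzoquinone | O=C1C=C(OC)C(=O)C(Br)=C1Br
F8 | step 6 | 3-bromo-2-(3,5-dimethoxyphenoxy)-5-methoxy-1,4-benzoquinone | O=C1C=C(OC)C(=O)C(Br)=C1Oc1cc(OC)cc(OC)c1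
A1 | direct plan | 2-[2-bromo-4-(2-bromo-6-formyl-3,5-dimethoxyphenoxy)-6-methoxyphenoxy]-4,6-dimethoxybenzene-1,3-dicarbaldehyde | O=Cc1c(Oc2cc(Br)c(Oc3c(C=O)c(OC)cc(OC)c3C=O)c(OC)c2)c(Br)c(OC)cc1OC
A2 | direct plan | 2-[2-bromo-4-(2-bromo-6-hydroxy-3,5-dimethoxyphenoxy)-6-methoxyphenoxy]-4,6-dimethoxybenzene-1,3-diol | Oc1c(Oc2cc(Br)c(Oc3c(O)c(OC)cc(OC)c3O)c(OC)c2)c(Br)c(OC)cc1OC
A3 | direct plan | 1,3,6,10,12-pentamethoxy-[1]benzofuro[3,2-a]oxanthrene-4,9-diol | Oc1c(OC)cc(OC)c2c1Oc1c(OC)cc3oc4c(O)c(OC)cc(OC)c4c3c1O2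
A4 | direct plan | 4,9-bis(3,5-dimethoxyphenoxy)-1,3,6,10,12-pentamethoxy-[1]benzofuro[3,2-a]oxanthrene | COc1cc(OC)cc(Oc2c(OC)cc(OC)c3c2Oc2c(OC)cc4oc5c(Oc6cc(OC)cc(OC)c6)c(OC)cc(OC)c5c4c2O3)c1
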